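**Conventions and assumptions (remarks on the chemistry)**

- Ring atoms of every carbocycle keep the numbers of the target: C1 (OAc), C2=C3, C7 on C3, C4 (OH), C5 (OBz), C6 (OH). C1–C6 are the former C5, C6, C1, C2, C3, C4 of shikimic acid and C7 is its carboxyl carbon. β is the ring face of O5/O6, α the face of O1/O4. Compounds 1, 4, 5 and 6 are named with shikimate numbers.
- Stereochemical check: the (3R,4S) diol carbons of 1 become C5 and C6 with the sense required by 23, and oxygen added to the opposite face gives C1 and C4 as in 23. Compounds 10 and 12 as listed are therefore the correct enantiomers, and no structure needed correction.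
- Precursor design: the acetonide is kept because it is the most reliable facial shield and survives every step before its removal. C7 carries the benzoate of the target before the oxygenation. Commercial 1 is taken as enantiopure.

## Structural features

Compound 23 is a monocyclic cyclohexene (C1–C6, C2=C3) with one exocyclic carbon, C7, on C3; there is no second ring and no stereocentre outside the ring. C4, C5, C6 and C1 form an unbroken row of four oxygenated stereocentres: O1 and O4 are cis to each other on the α face, O5 and O6 are cis on the β face, so the neighbour relations are trans (C4/C5), cis (C5/C6) and trans (C6/C1). The five oxygens are in three states: acetate on O1, benzoate on O5 and on the primary O7, free hydroxyl on O4 and O6. The fragile elements are these esters in their setting: the O5 benzoate lies between two free vicinal hydroxyls, the O1 acetate is vicinal to O6–H and the O7 benzoate is 1,3 to O4–H, so base invites acyl migration, and O1, O4 and O7 are all allylic. The carbon skeleton is simple; the real difficulty is to build the trans,cis,trans tetrad in one absolute sense and then to tell O1 from O4 and O5 from O6. The key step uses the C1–C2=C3–C4 unit: two allylic oxygens cis to each other across the alkene and anti to the cis O5/O6 pair are what a suprafacial 1,4-addition of O2 to the C1=C2–C3=C4 diene of a cis-fused O5,O6-acetonide must leave. That diene, with C7 on the internal carbon C3, is a dehydrated and reduced shikimate, which fixes the chiral-pool source and the absolute configuration at C5 and C6.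

## Logic of the disconnections

23 ⇒ 22. The O4–H of 23 is traced to an O4–Si bond in 22. A silyl ether does not migrate under acid, keeps O4 out of the O5/O6 chemistry and, being bulky and pseudoaxial next to the C3 substituent, fixes the half-chair in which O5 is axial. The gain is that the last step only uncovers a hydroxyl. The forward step must cleave Si–O without base so that the O5 and O1 esters stay in place.

22 ⇒ 19 + 20 + 18. The O5–C(O)Ph bond of 22 is cut, but not as a direct acylation: O5 and O6 of 19 are first joined through the benzoyl carbon of 20 in the cyclic orthoester 21, which 18 then opens. Direct acylation of 19 would favour the more open, equatorial O6–H. The gain is that one reagent both selects the cis-diol and delivers the acyl group. The demand is regiochemical: the hemiorthoester from 21 must collapse with the acyl group on the axial O5.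

19 ⇒ 17. The two hydroxyls of 19 are reconnected through an isopropylidene carbon (two acetal C–O bonds) to give 17. This is the same acetal that shields the β face in the key step, so no extra protecting group is introduced. The forward hydrolysis must remove the acetal while the O4 silyl ether, the acetate and the benzoate stay, and the acetate must not move to the freed O6.

17 ⇒ 15 + 16. The O4–Si bond of 17 is cut to 15 and 16. It comes after the acetylation so that the only free hydroxyl left is the one to be silylated. No selectivity is asked of the step, only enough reactivity for a hindered allylic alcohol.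

15 ⇒ 13 + 14. The O1–acetyl bond of 15 is cut to 13 and 14. O1–H has the hydrogen-bearing C2 as neighbour, O4–H the fully substituted C3 with C7, and this steric difference is the handle that distinguishes the two oxygens delivered together by the key step. The gain is that the acetate of the target is installed without a protecting-group detour. The demand is monoacylation at O1 under kinetic control.

13 ⇒ 12. The two O–H bonds of 13 are exchanged for the O–O bond of 12. This turns a cis-1,4-diol into a bicyclic peroxide that one cycloaddition can make. The forward reduction must break only the O–O bond and leave the C–O bonds, the alkene and the benzoate intact.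

12 ⇒ 10 + 11. The C1–O and C4–O bonds of 12 are cut together, which opens the dioxine ring, removes two stereocentres and returns the alkene C2=C3 to the diene C1=C2–C3=C4 of 10; the two oxygen atoms are those of 11. This is the strategic simplification: four stereocentres become two, both inherited from the chiral pool. The forward step needs addition on the α face only, and cycloaddition in preference to the ene pathway and to dimerization of 10.

10 ⇒ 8 + 9. The O7–benzoyl bond of 10 is cut to 8 and 9. The ester is installed before the oxygenation because O7 is then the only hydroxyl in the molecule, and because an acylated O7 does not steer singlet oxygen as a free allylic hydroxyl can. The demand is a mild acylation that neither aromatizes nor dimerizes the diene.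

8 ⇒ 7. The two C7–H bonds of 8 are traced to the ester carbonyl of 7, a change of oxidation level only. The ester is what the chiral pool provides, and it also acidifies the ring hydrogen removed in the preceding elimination. The reduction must be a 1,2-addition to a doubly unsaturated ester.

7 ⇒ 5. The C1=C2 bond of 7 (target numbering) is traced to a C1–O and a C2–H bond in 5, by way of the sulfonate 6. The hydroxyl given up is the one stereocentre that the cycloaddition later re-creates at C1, so its loss costs nothing and buys the diene. The forward elimination must run towards C2 only, and the base must not substitute at C1.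

5 ⇒ 1 + 2 + 3. The ester O–CH3 bond and the two acetal C–O bonds of 5 are cut to 1, 2 and 3, with 4 in between. This ends at an inexpensive natural product that holds all seven carbons, the cis O5/O6 pair in the correct absolute configuration and a third hydroxyl placed for the elimination. The demand is that the acetal forms on the cis pair and not on the trans pair.

## Other disconnections considered

Alternative 1: The cut is made inside the ring. C3 is removed as a dibromocarbene carbon, so that the cyclohexene comes from a cyclopentene (C1, C2, C4, C5, C6) of the pentose pool; A1 (D-ribose) supplies C5 and C6 with the correct absolute sense.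
- Forward key step: the silylated dibromocyclopropane A2 would be reached from A1 by chain adjustment, ring-closing metathesis, silylation and dibromocarbene addition. It is drawn with the cyclopropane on the face away from the dioxolane, a configuration that the ring opening erases. With AgOCOCF3 in wet acetone, loss of the endo bromide is concerted with disrotatory opening of the C2–C4 bond to a bromo-substituted allyl cation over C2–C3–C4. Water would have to enter at C4 on the α face to give A3.
- In its favour: O1 (silyl ether) and O4 (free hydroxyl) emerge already differentiated by construction. This is better than the chosen plan, where they are told apart only by a steric bias in step 7. The O5/O6 acetonide, and therefore the end game at O5/O6, is the same as in the chosen plan (equal). The vinyl bromide is a clean handle for C7.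
- Against it here: C7 is not yet in the molecule and must be added at C3 by a palladium-mediated carbonylation or hydroxymethylation, followed by adjustment and benzoylation. Water can attack the unsymmetrical cation at C2 as well as at C4 and from either face, so one regiochemical and one stereochemical question replace the single facial question of the cycloaddition. The differentiation also comes out the wrong way round for direct use (O1 must become the acetate and O4 the free hydroxyl), so protecting-group exchanges remain.
- Comparison: on mechanism the chosen plan is the more predictable, since a pericyclic addition makes both C–O bonds cis by necessity while a cation capture does not. On step count the alternative should be several steps longer because of the cyclopentene construction and the late C7 installation.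

Alternative 2: The bonds cut are C5–O and C6–O, so that the ring comes from an aromatic precursor by way of the quinone monoketal A4, in which C1 is masked as a dimethyl ketal and C7 is already attached.
- Forward key step: enantioselective reduction of the C4 carbonyl of A4 (for instance a Corey–Bakshi–Shibata reduction) and silylation would give A5. OsO4 with N-methylmorpholine N-oxide would then have to dihydroxylate C5=C6 on the face opposite the C4 silyloxy group to give A6; no ring is closed.
- In its favour: the skeleton including C7 is reached in very few steps from a cheap arene, which is better than the chosen plan on step count up to that point. O4 is differentiated from the outset and O1 is held at the ketone level, so the O1/O4 problem of the chosen plan does not arise (better). The syn addition guarantees the cis O5/O6 pair, and the later O5/O6 differentiation is the same problem as in the chosen plan (equal).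
- Against it here: the absolute configuration hangs on one catalytic reduction of a cross-conjugated dienone, whereas the chosen plan inherits it from an enantiopure natural product. Dienol ketals aromatize readily by loss of methanol under traces of acid. OsO4 has to choose the disubstituted C5=C6 over the trisubstituted C2=C3, and the right face with only one allylic stereocentre to guide it. C1 remains to be set by hydride addition to the unmasked enone from the β face, syn to O6, which is the contrasteric direction and would need hydroxyl-directed delivery.
- Comparison: the chosen plan sets C1 and C4 together and needs no late carbonyl reduction. The alternative is shorter on paper but carries three independent selectivity questions (enantioselectivity, site and face of osmylation, face of the C1 reduction) where the chosen route has one substrate-controlled facial question.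

Alternative 3: The cut is the C1–C2 ring bond. C2 is the methyl carbon and C3 the C5 carbonyl of the 6-deoxyhexos-5-ulose A8, which would come from A7 (L-rhamnose) by acetonide formation on its cis-2,3-diol (the future O6/O5) and oxidation at C5; the L-manno configuration matches C4, C5 and C6 of 23.
- Forward key step: an amine (the enantiomer of proline matched to A8, or Et3N) generates the methyl-ketone enamine or enol, which attacks the aldehyde intramolecularly in a 6-(enolendo)-exo-trig aldol. This closes the carbocycle and creates the C1 carbinol of A9.
- In its favour: three stereocentres and the O5/O6 acetonide come from a cheap sugar with the correct absolute sense (equal to the chiral-pool economy of the chosen plan). The carbocyclization is a metal-free C–C bond formation. O1 (β to the ketone) and O4 (α to it) are chemically distinct, a point on which the alternative is at least the equal of the chosen plan.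
- Against it here: C7 is missing and C3 is a ketone, so the C2=C3–C7 unit has still to be built (regioselective enol triflate towards C2, carbonylation, reduction, benzoylation). The β-hydroxy ketone A9 can lose water across C1–C2 and so destroy the centre just made. The C1 configuration rests on aldol diastereocontrol and not on a cycloaddition that fixes C1 and C4 together. A8 itself costs several protecting-group and oxidation steps.
- Comparison: on step economy the alternative should be clearly longer than the chosen plan, which starts with the carbocycle and C7 in place.

Key step: step 5

## Route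

Step 1
Reactants: 1 (−)-shikimic acid; 2 methanol; 3 2,2-dimethoxypropane
Product: 5 methyl 3,4-O-isopropylideneshikimate, via methyl shikimate 4 (not isolated)
Conditions: 10-camphorsulfonic acid (cat.), MeOH, reflux; evaporate; Me2C(OMe)2, acetone, rt (same flask, same acid)
Reagents that add atoms: methanol, CO; 2,2-dimethoxypropane, COC(C)(C)OC
Why: Fischer esterification followed by acid-catalysed transacetalization; the dioxolane should form only on the cis 3,4-diol because a five-membered acetal across the trans 4,5-diol is strained. No stereocentre is touched.

Step 2
Reactants: 5 methyl 3,4-O-isopropylideneshikimate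
Product: 7 methyl (3R,4S)-3,4-(isopropylidenedioxy)cyclohexa-1,5-diene-1-carboxylate, via shikimate 5-O-triflate 6 (not isolated)
Conditions: Tf2O, pyridine, CH2Cl2, −20 °C; evaporate; CsOAc, DMF, rt
Reagents that add atoms: none
Why: Sulfonylation of the remaining hydroxyl, then E2 elimination: acetate removes the ring-CH2 hydrogen anti to the triflate, which is allylic and vinylogously activated by the ester. Substitution from the dioxolane face is hindered and the acetal C–H on the other side is syn to the leaving group, so only the conjugated diene should form.

Step 3
Reactants: 7 methyl (3R,4S)-3,4-(isopropylidenedioxy)cyclohexa-1,5-diene-1-carboxylate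
Product: 8 [(3R,4S)-3,4-(isopropylidenedioxy)cyclohexa-1,5-dien-1-yl]methanol
Conditions: iBu2AlH (2.5 equiv), CH2Cl2, −78 °C; aq. potassium sodium tartrate
Reagents that add atoms: none
Why: 1,2-Reduction of a conjugated ester by an aluminium hydride at low temperature; two hydrides are delivered to C7 while the diene and the acetal are left alone. No stereocentre is involved.

Step 4
Reactants: 8 [(3R,4S)-3,4-(isopropylidenedioxy)cyclohexa-1,5-dien-1-yl]methanol; 9 benzoyl chloride
Product: 10 [(3R,4S)-3,4-(isopropylidenedioxy)cyclohexa-1,5-dien-1-yl]methyl benzoate
Conditions: BzCl, pyridine, 4-(dimethylamino)pyridine (cat.), CH2Cl2, 0 °C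
Reagents that add atoms: benzoyl chloride, O=C(Cl)c1ccccc1
Why: Acylation of a primary allylic alcohol under nucleophilic catalysis; it places the C7 ester of the target while O7 is the only hydroxyl present. The cold, weakly basic medium should leave the sensitive diene untouched.

Step 5
Reactants: 10 [(3R,4S)-3,4-(isopropylidenedioxy)cyclohexa-1,5-dien-1-yl]methyl benzoate; 11 dioxygen
Product: 12 1α,4α-epidioxy-3-(benzoyloxymethyl)-5β,6β-(isopropylidenedioxy)cyclohex-2-ene
Conditions: O2 (1 atm), tetraphenylporphyrin (cat.), visible light, CH2Cl2, −30 °C
Reagents that add atoms: dioxygen, O=O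
Why: Excited tetraphenylporphyrin passes its triplet energy to O2, and the singlet oxygen so formed adds to the ring diene C1=C2–C3=C4 in a suprafacial [4+2] cycloaddition that makes the C1–O and C4–O bonds and moves the alkene to C2=C3. The closest known reaction type is the photooxygenation of arene cis-dihydrodiol acetonides to anti endoperoxides, followed by peroxide reduction to conduritol-type diols. The one ring closed is the six-membered 3,6-dihydro-1,2-dioxine, formed pericyclically as the peroxide bridge of a 2,3-dioxabicyclo[2.2.2]octene, so O1 and O4 are necessarily cis. Both new stereocentres, C1 and C4, are set by the substrate: the cis-fused dioxolane and its inward methyl group cover the β face, so oxygen should approach the α face and both oxygens end anti to O5 and O6. The step needs π-facial selectivity, which the acetonide supplies. It needs cycloaddition to win over the ene reaction at the C7 or C5/C6 hydrogens, which the ring-enforced s-cis geometry and the acylated, non-directing O7 should ensure. It must also outrun Diels–Alder dimerization of 10, which low temperature and dilution address. The absolute configuration is inherited from C5 and C6, which stem from 1.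

Step 6
Reactants: 12 1α,4α-epidioxy-3-(benzoyloxymethyl)-5β,6β-(isopropylidenedioxy)cyclohex-2-ene
Product: 13 3-(benzoyloxymethyl)-5β,6β-(isopropylidenedioxy)cyclohex-2-ene-1α,4α-diol
Conditions: thiourea (2.2 equiv), MeOH, 0 °C → rt
Reagents that add atoms: none
Why: Thiourea reduces the O–O bond of bicyclic endoperoxides by attack of sulfur on oxygen under neutral conditions. The C–O bonds are not broken, so the cis-1,4-diol keeps the C1 and C4 configurations, and the alkene and the benzoate are inert.

Step 7
Reactants: 13 3-(benzoyloxymethyl)-5β,6β-(isopropylidenedioxy)cyclohex-2-ene-1α,4α-diol; 14 acetyl chloride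
Product: 15 1α-acetoxy-3-(benzoyloxymethyl)-5β,6β-(isopropylidenedioxy)cyclohex-2-en-4α-ol
Conditions: AcCl (1.05 equiv), 2,4,6-collidine, CH2Cl2, −78 °C
Reagents that add atoms: acetyl chloride, CC(=O)Cl
Why: Kinetic, sterically controlled monoacylation with an acid chloride and a hindered pyridine base at low temperature. O1–H (pseudoequatorial, next to C2–H) should react well before O4–H, which is pseudoaxial and flanked by the C3–C7 branch; no stereocentre changes.

Step 8
Reactants: 15 1α-acetoxy-3-(benzoyloxymethyl)-5β,6β-(isopropylidenedioxy)cyclohex-2-en-4α-ol; 16 tert-butyldimethylsilyl trifluoromethanesulfonate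
Product: 17 1α-acetoxy-3-(benzoyloxymethyl)-4α-(tert-butyldimethylsilyloxy)-5β,6β-(isopropylidenedioxy)cyclohex-2-ene
Conditions: TBSOTf, 2,6-lutidine, CH2Cl2, −40 → 0 °C
Reagents that add atoms: tert-butyldimethylsilyl trifluoromethanesulfonate, CC(C)(C)[Si](C)(C)OS(=O)(=O)C(F)(F)F
Why: Silylation of a hindered secondary alcohol with a silyl triflate and a hindered base; the esters and the acetonide tolerate these conditions at low temperature.

Step 9
Reactants: 17 1α-acetoxy-3-(benzoyloxymethyl)-4α-(tert-butyldimethylsilyloxy)-5β,6β-(isopropylidenedioxy)cyclohex-2-ene; 18 water
Product: 19 1α-acetoxy-3-(benzoyloxymethyl)-4α-(tert-butyldimethylsilyloxy)cyclohex-2-ene-5β,6β-diol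
Conditions: AcOH–H2O (4:1), 50 °C
Reagents that add atoms: none
Why: Acid-catalysed hydrolysis of the isopropylidene acetal, in which the oxygen of water leaves as acetone and only hydrogen stays in the product. The hindered secondary silyl ether and the two esters should react much more slowly, and acyl migration is slow in acid.

Step 10
Reactants: 19 1α-acetoxy-3-(benzoyloxymethyl)-4α-(tert-butyldimethylsilyloxy)cyclohex-2-ene-5β,6β-diol; 20 trimethyl orthobenzoate; 18 water
Product: 22 1α-acetoxy-5β-benzoyloxy-3-(benzoyloxymethyl)-4α-(tert-butyldimethylsilyloxy)cyclohex-2-en-6β-ol, via cyclic orthobenzoate 21 (not isolated)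
Conditions: PhC(OMe)3, 10-camphorsulfonic acid (cat.), CH2Cl2, rt; then AcOH–H2O (4:1), 0 °C → rt
Reagents that add atoms: trimethyl orthobenzoate, COC(OC)(OC)c1ccccc1; water, O
Why: Acid-catalysed exchange should give the cis-fused cyclic orthobenzoate on O5/O6, and mild aqueous acid opens it through a hemiorthoester whose stereoelectronically controlled collapse leaves the acyl group on the axial oxygen (regioselective orthoester hydrolysis, well established for cis-diols on six-membered rings). With the O4 silyl ether held pseudoaxial by allylic 1,2-strain against C7, O5 is the axial oxygen, so the benzoate should end on C5 and O6 is released.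

Step 11
Reactants: 22 1α-acetoxy-5β-benzoyloxy-3-(benzoyloxymethyl)-4α-(tert-butyldimethylsilyloxy)cyclohex-2-en-6β-ol
Product: 23 [(3R,4S,5R,6S)-3-acetoxy-5-benzoyloxy-4,6-dihydroxycyclohex-1-en-1-yl]methyl benzoate
Conditions: HF·pyridine, pyridine, THF, 0 °C → rt
Reagents that add atoms: none
Why: Fluoride-assisted Si–O cleavage under buffered, weakly acidic conditions removes the silyl ether without the alkoxide basicity that would move the O5 benzoate or the O1 acetate onto a neighbouring hydroxyl. No stereocentre is touched.

## Compound list

1 | (−)-shikimic acid, (3R,4S,5R)-3,4,5-trihydroxycyclohex-1-ene-1-carboxylic acid | OC(=O)C1=C[C@@H](O)[C@@H](O)[C@H](O)C1 | starting material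
2 | methanol | CO | starting material
3 | 2,2-dimethoxypropane | COC(C)(C)OC | starting material
4 | methyl shikimate, methyl (3R,4S,5R)-3,4,5-trihydroxycyclohex-1-ene-1-carboxylate | COC(=O)C1=C[C@@H](O)[C@@H](O)[C@H](O)C1 | intermediate (not isolated)
5 | methyl 3,4-O-isopropylideneshikimate (free 5-hydroxyl trans to the dioxolane) | COC(=O)C1=C[C@H]2OC(C)(C)O[C@H]2[C@H](O)C1 | intermediate
6 | methyl 3,4-O-isopropylidene-5-O-(trifluoromethylsulfonyl)shikimate | COC(=O)C1=C[C@H]2OC(C)(C)O[C@H]2[C@H](OS(=O)(=O)C(F)(F)F)C1 | intermediate (not isolated)
7 | methyl (3R,4S)-3,4-(isopropylidenedioxy)cyclohexa-1,5-diene-1-carboxylate | COC(=O)C1=C[C@H]2OC(C)(C)O[C@H]2C=C1 | intermediate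
8 | [(3R,4S)-3,4-(isopropylidenedioxy)cyclohexa-1,5-dien-1-yl]methanol | OCC1=C[C@H]2OC(C)(C)O[C@H]2C=C1 | intermediate
9 | benzoyl chloride | O=C(Cl)c1ccccc1 | starting material
10 | [(3R,4S)-3,4-(isopropylidenedioxy)cyclohexa-1,5-dien-1-yl]methyl benzoate (target numbering: diene C1=C2–C3=C4, C7H2OBz on C3, β-acetonide on O5/O6) | C1=CC(COC(=O)c2ccccc2)=C[C@H]3OC(C)(C)O[C@@H]13 | intermediate
11 | dioxygen | O=O | starting material
12 | 1α,4α-epidioxy-3-(benzoyloxymethyl)-5β,6β-(isopropylidenedioxy)cyclohex-2-ene (2,3-dioxabicyclo[2.2.2]oct-5-ene, peroxide bridge anti to the dioxolane) | O4[C@@H]1C=C(COC(=O)c2ccccc2)[C@H](O4)[C@H]3OC(C)(C)O[C@@H]13 | intermediate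
13 | 3-(benzoyloxymethyl)-5β,6β-(isopropylidenedioxy)cyclohex-2-ene-1α,4α-diol | O[C@@H]1C=C(COC(=O)c2ccccc2)[C@H](O)[C@H]3OC(C)(C)O[C@@H]13 | intermediate
14 | acetyl chloride | CC(=O)Cl | starting material
15 | 1α-acetoxy-3-(benzoyloxymethyl)-5β,6β-(isopropylidenedioxy)cyclohex-2-en-4α-ol | CC(=O)O[C@@H]1C=C(COC(=O)c2ccccc2)[C@H](O)[C@H]3OC(C)(C)O[C@@H]13 | intermediate
16 | tert-butyldimethylsilyl trifluoromethanesulfonate | CC(C)(C)[Si](C)(C)OS(=O)(=O)C(F)(F)F | starting material
17 | 1α-acetoxy-3-(benzoyloxymethyl)-4α-(tert-butyldimethylsilyloxy)-5β,6β-(isopropylidenedioxy)cyclohex-2-ene | CC(=O)O[C@@H]1C=C(COC(=O)c2ccccc2)[C@H](O[Si](C)(C)C(C)(C)C)[C@H]3OC(C)(C)O[C@@H]13 | intermediate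
18 | water | O | starting material
19 | 1α-acetoxy-3-(benzoyloxymethyl)-4α-(tert-butyldimethylsilyloxy)cyclohex-2-ene-5β,6β-diol | CC(=O)O[C@@H]1C=C(COC(=O)c2ccccc2)[C@H](O[Si](C)(C)C(C)(C)C)[C@@H](O)[C@H]1O | intermediate
20 | trimethyl orthobenzoate | COC(OC)(OC)c1ccccc1 | starting material
21 | O5,O6-(α-methoxybenzylidene) cyclic orthoester of 19 (both epimers at the orthoester carbon) | CC(=O)O[C@@H]1C=C(COC(=O)c2ccccc2)[C@H](O[Si](C)(C)C(C)(C)C)[C@H]3OC(OC)(c4ccccc4)O[C@@H]13 | intermediate (not isolated)
22 | 1α-acetoxy-5β-benzoyloxy-3-(benzoyloxymethyl)-4α-(tert-butyldimethylsilyloxy)cyclohex-2-en-6β-ol | CC(=O)O[C@@H]1C=C(COC(=O)c2ccccc2)[C@H](O[Si](C)(C)C(C)(C)C)[C@@H](OC(=O)c2ccccc2)[C@H]1O | intermediate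
23 | [(3R,4S,5R,6S)-3-acetoxy-5-benzoyloxy-4,6-dihydroxycyclohex-1-en-1-yl]methyl benzoate (1α-acetoxy-5β-benzoyloxy-3-(benzoyloxymethyl)cyclohex-2-ene-4α,6β-diol) | CC(=O)O[C@@H]1C=C(COC(=O)c2ccccc2)[C@H](O)[C@@H](OC(=O)c2ccccc2)[C@H]1O | target

## Step count and least certain steps

Total step count: 11. Longest linear sequence: 11 steps (1 → 23); the route is linear and every other starting material is a commercial reagent.

Step 5 (key step). What may go wrong: hydrogen abstraction in an ene process (at C7 or at C5/C6) competing with the cycloaddition, Diels–Alder dimerization of 10 before it is oxygenated, or rearrangement of the peroxide bridge under base, heat or light during isolation. Fallback, a peroxide-free 1,4-dioxygenation: set out from 8. Hydroxyl-directed epoxidation of its C3=C4 bond on the α face with VO(acac)2 and tert-butyl hydroperoxide should give the vinyl epoxy alcohol F1, and benzoylation of O7 the epoxy benzoate F2. Pd(PPh3)4 with acetic acid then opens the vinyl epoxide in the Tsuji–Trost 1,4-sense: zerovalent palladium ionizes the allylic C3–O bond with inversion and acetate attacks C1 anti to the metal, so the acetate ends cis to O4. The path comes back to the route at 15 and also makes step 7 unnecessary.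

Step 7. What may go wrong: insufficient site discrimination between the two allylic hydroxyls, with acylation at O4 or at both oxygens. Fallback, inverted order of protection: set out from 13. Silylate the more accessible O1–H with chlorotriethylsilane and imidazole at low temperature to the C1 triethylsilyl ether F3; a silyl chloride is usually more sensitive to steric differences than an acyl chloride. Cap O4 with TBSOTf and 2,6-lutidine to give the bis-silyl ether F4, remove the triethylsilyl group selectively with pyridinium p-toluenesulfonate in methanol to give the C1 alcohol F5, and acetylate it with acetic anhydride, pyridine and 4-(dimethylamino)pyridine. This comes back to the route at 17.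

Step 9. What may go wrong: loss of the silyl ether together with the acetal in aqueous acid, or acid-promoted drift of the acetate from O1 to the freed O6. Fallback, global deprotection and unprotected orthoester opening: set out from 17. Aqueous trifluoroacetic acid removes both the acetal and the silyl group to give the 4,5,6-triol F6. Trimethyl orthobenzoate with 10-camphorsulfonic acid should engage only the cis O5/O6 pair, giving the cyclic orthobenzoate F7, since a five-membered orthoester across the trans O4/O5 pair is strained. Aqueous acetic acid opens F7 to the axial O5 benzoate, and the path comes back to the route at 23. It is shorter but relies on the free O4–H alone to hold the conformation.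

Step 10. What may go wrong: collapse of the hemiorthoester towards the O6 ester if the half-chair with O5 equatorial is populated, or acid-catalysed equilibration of the benzoate between O5 and O6 after opening. Fallback, steric instead of stereoelectronic differentiation: set out from 19. Chlorotriethylsilane and imidazole at low temperature should silylate the equatorial O6–H, which is remote from the bulky O4 silyl ether, to give the C6 triethylsilyl ether F8. Benzoyl chloride with pyridine and 4-(dimethylamino)pyridine then acylates the remaining O5–H to give the bis-silyl C5 benzoate F9, and HF·pyridine removes both silyl groups. The path comes back to the route at 23.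

## Further compounds

F1 | step 5 | 3α,4α-epoxy-3-(hydroxymethyl)-5β,6β-(isopropylidenedioxy)cyclohex-1-ene (vinyl epoxy alcohol) | C1=C[C@]2(CO)O[C@@H]2[C@H]3OC(C)(C)O[C@@H]13
F2 | step 5 | 3α,4α-epoxy-3-(benzoyloxymethyl)-5β,6β-(isopropylidenedioxy)cyclohex-1-ene (epoxy benzoate) | C1=C[C@]2(COC(=O)c4ccccc4)O[C@@H]2[C@H]3OC(C)(C)O[C@@H]13
F3 | step 7 | 3-(benzoyloxymethyl)-5β,6β-(isopropylidenedioxy)-1α-(triethylsilyloxy)cyclohex-2-en-4α-ol | CC[Si](CC)(CC)O[C@@H]1C=C(COC(=O)c2ccccc2)[C@H](O)[C@H]3OC(C)(C)O[C@@H]13
F4 | step 7 | 3-(benzoyloxymethyl)-4α-(tert-butyldimethylsilyloxy)-5β,6β-(isopropylidenedioxy)-1α-(triethylsilyloxy)cyclohex-2-ene | CC[Si](CC)(CC)O[C@@H]1C=C(COC(=O)c2ccccc2)[C@H](O[Si](C)(C)C(C)(C)C)[C@H]3OC(C)(C)O[C@@H]13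
F5 | step 7 | 3-(benzoyloxymethyl)-4α-(tert-butyldimethylsilyloxy)-5β,6β-(isopropylidenedioxy)cyclohex-2-en-1α-ol | O[C@@H]1C=C(COC(=O)c2ccccc2)[C@H](O[Si](C)(C)C(C)(C)C)[C@H]3OC(C)(C)O[C@@H]13
F6 | step 9 | 1α-acetoxy-3-(benzoyloxymethyl)cyclohex-2-ene-4α,5β,6β-triol | CC(=O)O[C@@H]1C=C(COC(=O)c2ccccc2)[C@H](O)[C@@H](O)[C@H]1O
F7 | step 9 | O5,O6-(α-methoxybenzylidene) cyclic orthoester of F6 (both epimers at the orthoester carbon) | CC(=O)O[C@@H]1C=C(COC(=O)c2ccccc2)[C@H](O)[C@H]3OC(OC)(c4ccccc4)O[C@@H]13
F8 | step 10 | 1α-acetoxy-3-(benzoyloxymethyl)-4α-(tert-butyldimethylsilyloxy)-6β-(triethylsilyloxy)cyclohex-2-en-5β-ol | CC(=O)O[C@@H]1C=C(COC(=O)c2ccccc2)[C@H](O[Si](C)(C)C(C)(C)C)[C@@H](O)[C@H]1O[Si](CC)(CC)CC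
F9 | step 10 | 1α-acetoxy-5β-benzoyloxy-3-(benzoyloxymethyl)-4α-(tert-butyldimethylsilyloxy)-6β-(triethylsilyloxy)cyclohex-2-ene | CC(=O)O[C@@H]1C=C(COC(=O)c2ccccc2)[C@H](O[Si](C)(C)C(C)(C)C)[C@@H](OC(=O)c2ccccc2)[C@H]1O[Si](CC)(CC)CC
A1 | alternative 1 | D-ribose (open-chain form) | O=C[C@H](O)[C@H](O)[C@H](O)CO
A2 | alternative 1 | 6,6-dibromo-2-(tert-butyldimethylsilyloxy)-3,4-(isopropylidenedioxy)bicyclo[3.1.0]hexane (silyl ether and cyclopropane both trans to the dioxolane) | CC(C)(C)[Si](C)(C)O[C@@H]1[C@@H]2C(Br)(Br)[C@@H]2[C@H]3OC(C)(C)O[C@@H]13
A3 | alternative 1 | 3-bromo-1α-(tert-butyldimethylsilyloxy)-5β,6β-(isopropylidenedioxy)cyclohex-2-en-4α-ol | CC(C)(C)[Si](C)(C)O[C@@H]1C=C(Br)[C@H](O)[C@H]2OC(C)(C)O[C@@H]12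
A4 | alternative 2 | 2-(benzoyloxymethyl)-4,4-dimethoxycyclohexa-2,5-dien-1-one (quinone monoketal) | COC1(OC)C=C(COC(=O)c2ccccc2)C(=O)C=C1
A5 | alternative 2 | 3-(benzoyloxymethyl)-4α-(tert-butyldimethylsilyloxy)-1,1-dimethoxycyclohexa-2,5-diene (silylated dienol ketal, C4 as in 23) | COC1(OC)C=C(COC(=O)c2ccccc2)[C@H](O[Si](C)(C)C(C)(C)C)C=C1
A6 | alternative 2 | 3-(benzoyloxymethyl)-4α-(tert-butyldimethylsilyloxy)-1,1-dimethoxycyclohex-2-ene-5β,6β-diol | COC1(OC)C=C(COC(=O)c2ccccc2)[C@H](O[Si](C)(C)C(C)(C)C)[C@@H](O)[C@H]1O
A7 | alternative 3 | L-rhamnose (open-chain form) | C[C@H](O)[C@H](O)[C@@H](O)[C@@H](O)C=O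
A8 | alternative 3 | 6-deoxy-2,3-O-isopropylidene-L-lyxo-hexos-5-ulose | CC(=O)[C@H](O)[C@H]1OC(C)(C)O[C@H]1C=O
A9 | alternative 3 | 5β,6β-(isopropylidenedioxy)-3-oxocyclohexane-1α,4α-diol | O[C@@H]1CC(=O)[C@H](O)[C@H]2OC(C)(C)O[C@@H]12
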